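At 20 h, the last reading of each run so far, I asked what share of the substrate charged stood as target, whatever the charge. I call minus the natural logarithm of one minus that share the reach, and this reach was the quantity I carried through the argument.

| setting | west | north | north-east | north-west | south-west |
|---|---|---|---|---|---|
| substrate | 1.00 M | 0.400 M | 3.00 M | 1.00 M | 0.330 M |
| free catalyst | 0.0200 M | 0.0200 M | 0.0200 M | 0.0600 M | 0.0100 M |
| time |  |  |  |  | 20 h |

| run | time / h | [target] / M |
|---|---|---|
| west run | 1.5 | 0.051 |
| west run | 4.6 | 0.137 |
| west run | 8.8 | 0.213 |
| west run | 14 | 0.280 |
| west run | 20 | 0.320 |
| north run | 1.5 | 0.018 |
| north run | 4.6 | 0.057 |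
| north run | 8.8 | 0.085 |
| north run | 14 | 0.111 |
| north run | 20 | 0.126 |
| north-east run | 1.5 | 0.152 |
| north-east run | 4.6 | 0.406 |
| north-east run | 8.8 | 0.654 |
| north-east run | 14 | 0.844 |
| north-east run | 20 | 0.955 |
| north-west run | 1.5 | 0.096 |
| north-west run | 4.6 | 0.242 |
| north-west run | 8.8 | 0.377 |
| north-west run | 14 | 0.466 |
| north-west run | 20 | 0.513 |

(each reading ± 0.003 M)

1. the power of [substrate] that the first rate follows, about the charge of the west run; measure it at two percent of substrate made into target (one fixed amount of target, the same in the runs compared)
2. the power of [free catalyst] that the first rate follows, about the charge of the west run; measure it at two percent of substrate made into target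
3. target in the south-west run at 20 h, as a share of the substrate charged

- Overall: substrate -> target, with free catalyst as catalyst.
- Constant volume, constant temperature.
- An order is taken over about fifteen percent of the charge, up and down.

The west flask had a reach of 0.386. The north flask gave 0.378 and the north-east flask 0.383, so with c(free catalyst) held at 0.0200 M, a charge of substrate changed the reach very little, and I read the reaction as first order in substrate. The north-west flask, with 0.0600 M of free catalyst, reached 0.719, which makes the average power of c(free catalyst) 0.568 over that span.

The south-west flask has 0.0100 M of free catalyst, so I bracketed it from two ends. For the floor I let the reach follow c(free catalyst) to the power one, which gives half the west reach and a yield of 17.5%. For the ceiling I assumed that the power does not drop as the catalyst thins, and I kept 0.568, which gives 22.9%.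

The forecast gave 1.04 for the substrate order, 0.65 for the catalyst order and 21.5% for the yield, arguing that “the local order at 0.02 M is somewhat higher”. Its yield lay inside my bracket, lower than my ceiling and higher than my floor.

The south-west flask gave 20.9%. About the charge of the west flask, the orders were 1.0 in substrate and 0.60 in free catalyst, and the forecast stood within the margin on each. At the same amount of target, the north-west rate was 1.9 times the west rate.

    2 free catalyst ⇌ catalyst dimer, settled at all times (239.0 /M)
    free catalyst + substrate → target + free catalyst (6.480 /M/h)
    free catalyst → spent catalyst (0.1526 /h)
    target → decomposed product (0.02390 /h)

The south-west reach was 0.234. Set against the west reach of 0.386, it gives a power of 0.721 between 0.0100 M and 0.0200 M of free catalyst, higher than the 0.568 of the span above.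

(The data were generated by integration with constants of no real substance, and the scatter is random.)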